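**Retrosynthetic overview**
- The target is cut at the C5–O ester bond into a hydroxy-lactone core (acid masked as a tert-butyl ester) and a silyl-protected dienoic acid; one acidic deprotection ends the route.
- Dienoic acid: the C2'–C3' bond and the (4E)-trisubstituted alkene come from a Johnson–Claisen [3,3]-sigmatropic rearrangement of a 2-methylallylic alcohol, followed by selenoxide dehydrogenation. The allylic alcohol comes from an α-methyl aldehyde and isopropenyl Grignard.
- The aldehyde carries both side-chain stereocentres as bought: C6' from (R)-β-citronellene and C11' from (S)-propylene oxide, joined by a copper-catalysed Grignard epoxide opening.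
- Core: both ring stereocentres are bought in L-tartrate, taken to (3S,4S)-hexa-1,5-diene-3,4-diol, then its mono-acrylate.
- Ring order: there is one ring, the dihydropyranone, closed by ring-closing metathesis (followed in the same pot by cross-metathesis) before the two fragments are joined.

Assumption: lactone atoms are numbered O1, C2(=O), C3=C4, C5, C6; side-chain acid carbons are primed (C1' = ester carbonyl, C12' = terminal methyl); compounds 1, 5 and 18 are bought as single enantiomers.

**Step 1**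
Reactants: 1 (R)-β-citronellene [(3R)-3,7-dimethylocta-1,6-diene]
Product: 3 (4R)-4-methylhex-5-en-1-ol, via aldehyde 2 (not isolated)
Conditions: O3 (1.0 equiv, Sudan Red 7B end point), CH2Cl2/MeOH, −78 °C; then NaBH4, −78 °C to rt
Reagents that add atoms: ozone, O=[O+][O-]
Why: Chemoselective ozonolysis cleaves the electron-rich trisubstituted alkene much faster than the vinyl group, and the borohydride work-up gives the primary alcohol without touching the bought C6' centre.

**Step 2**
Reactants: 3 (4R)-4-methylhex-5-en-1-ol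
Product: 4 (3R)-6-bromo-3-methylhex-1-ene
Conditions: CBr4, PPh3, CH2Cl2, 0 °C
Reagents that add atoms: carbon tetrabromide, BrC(Br)(Br)Br
Why: Appel bromination is an SN2 displacement at the primary carbon, remote from the stereocentre.

**Step 3**
Reactants: 4 (3R)-6-bromo-3-methylhex-1-ene; 5 (S)-propylene oxide [(2S)-2-methyloxirane]
Product: 7 (2S,7R)-7-methylnon-8-en-2-ol, via Grignard reagent 6 (not isolated)
Conditions: Mg, THF, ≤30 °C; then CuI (10 mol %), 5, −30 to 0 °C; aq. NH4Cl
Reagents that add atoms: magnesium, [Mg] (held only in 6)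
Why: Copper-catalysed SN2 opening of the epoxide by the Grignard reagent at the unsubstituted carbon leaves the bought (S) centre untouched as C11' (the Grignard is formed at or below 30 °C to suppress 5-hexenyl radical cyclisation).

**Step 4**
Reactants: 7 (2S,7R)-7-methylnon-8-en-2-ol
Product: 8 tert-butyldimethyl{[(2S,7R)-7-methylnon-8-en-2-yl]oxy}silane
Conditions: TBSCl, imidazole, DMF, rt
Reagents that add atoms: tert-butyldimethylsilyl chloride, CC(C)(C)[Si](C)(C)Cl
Why: Standard silylation of the secondary alcohol gives an ether that survives the ozonolysis, Grignard, Claisen, enolate and saponification steps.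

**Step 5**
Reactants: 8 tert-butyldimethyl{[(2S,7R)-7-methylnon-8-en-2-yl]oxy}silane
Product: 10 (2R,7S)-7-[(tert-butyldimethylsilyl)oxy]-2-methyloctanal, via ozonide 9 (not isolated)
Conditions: O3, CH2Cl2, −78 °C; then PPh3, −78 °C to rt; used crude
Reagents that add atoms: ozone, O=[O+][O-]
Why: Ozonolysis with reductive work-up converts the vinyl group into the aldehyde under cold neutral conditions that do not epimerise the α-methyl centre.

**Step 6**
Reactants: 10 (2R,7S)-7-[(tert-butyldimethylsilyl)oxy]-2-methyloctanal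
Product: 11 (4R,9S)-9-[(tert-butyldimethylsilyl)oxy]-2,4-dimethyldec-1-en-3-ol (both C3 epimers)
Conditions: CH2=C(CH3)MgBr, THF, −78 to 0 °C; aq. NH4Cl
Reagents that add atoms: isopropenylmagnesium bromide, C=C(C)[Mg]Br
Why: Grignard 1,2-addition gives the 2-methylallylic alcohol; its new carbinol centre is destroyed in the next step, so no selectivity is needed.

**Step 7**
Reactants: 11 (4R,9S)-9-[(tert-butyldimethylsilyl)oxy]-2,4-dimethyldec-1-en-3-ol
Product: 13 ethyl (4E,6R,11S)-11-[(tert-butyldimethylsilyl)oxy]-4,6-dimethyldodec-4-enoate, via ketene acetal 12 (not isolated)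
Conditions: CH3C(OEt)3 (6 equiv), EtCO2H (10 mol %), 140 °C, EtOH distilled off
Reagents that add atoms: triethyl orthoacetate, CCOC(C)(OCC)OCC
Why: The Johnson–Claisen [3,3]-sigmatropic rearrangement proceeds through a chair transition state with the C6' chain pseudo-equatorial, forming the C2'–C3' bond and the (4E)-trisubstituted alkene from either carbinol epimer while C6' and C11' are untouched.

**Step 8**
Reactants: 13 ethyl (4E,6R,11S)-11-[(tert-butyldimethylsilyl)oxy]-4,6-dimethyldodec-4-enoate
Product: 16 ethyl (2E,4E,6R,11S)-11-[(tert-butyldimethylsilyl)oxy]-4,6-dimethyldodeca-2,4-dienoate, via selenide 14 (not isolated), via selenoxide 15 (not isolated)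
Conditions: LiN(iPr)2, THF, −78 °C; PhSeBr, −78 °C; then 30% H2O2, pyridine, 0 °C to rt
Reagents that add atoms: phenylselanyl bromide, Br[Se]c1ccccc1 (held only in 14 and 15); hydrogen peroxide, OO (oxygen held only in 15)
Why: α-Selenenylation of the ester enolate followed by selenoxide syn-elimination can only use the C3' hydrogens and gives the conjugated (2E)-alkene.

**Step 9**
Reactants: 16 ethyl (2E,4E,6R,11S)-11-[(tert-butyldimethylsilyl)oxy]-4,6-dimethyldodeca-2,4-dienoate
Product: 17 (2E,4E,6R,11S)-11-[(tert-butyldimethylsilyl)oxy]-4,6-dimethyldodeca-2,4-dienoic acid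
Conditions: LiOH, THF/MeOH/H2O, rt to 40 °C; then 1 M HCl to pH 4, 0 °C
Reagents that add atoms: lithium hydroxide, [Li+].[OH-]
Why: Saponification of the ethyl ester leaves the silyl ether, the diene geometry and both stereocentres unchanged.

**Step 10**
Reactants: 18 dimethyl (4R,5R)-2,2-dimethyl-1,3-dioxolane-4,5-dicarboxylate (dimethyl 2,3-O-isopropylidene-L-tartrate)
Product: 20 (4S,5S)-2,2-dimethyl-4,5-divinyl-1,3-dioxolane, via dialdehyde 19 (not isolated)
Conditions: iBu2AlH (2.1 equiv), toluene, −78 °C; then Ph3P=CH2 (from Ph3PCH3Br, KOtBu, THF), −78 °C to rt; aq. potassium sodium tartrate work-up; product concentrated cold (volatile)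
Reagents that add atoms: methylenetriphenylphosphorane, C=P(c1ccccc1)(c1ccccc1)c1ccccc1
Why: Partial reduction of both esters and Wittig methylenation of the dialdehyde as it is released avoids isolating the epimerisable dialdehyde, and no bond to either tartrate stereocentre is broken (the descriptors become S only through CIP priorities).

**Step 11**
Reactants: 20 (4S,5S)-2,2-dimethyl-4,5-divinyl-1,3-dioxolane
Product: 21 (3S,4S)-hexa-1,5-diene-3,4-diol
Conditions: 1 M aq. HCl, MeOH, 45 °C
Reagents that add atoms: none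
Why: Acid-catalysed acetal hydrolysis breaks only the acetal C–O bonds, so both carbinol centres are retained.

**Step 12**
Reactants: 21 (3S,4S)-hexa-1,5-diene-3,4-diol
Product: 22 (3S,4S)-4-hydroxyhexa-1,5-dien-3-yl prop-2-enoate
Conditions: CH2=CHCOCl (0.9 equiv), 2,4,6-collidine, CH2Cl2, −78 to −40 °C; unreacted 21 recycled
Reagents that add atoms: acryloyl chloride, C=CC(=O)Cl
Why: Acylating either of the two homotopic hydroxyls of the C2-symmetric diol gives the same mono-ester (acyl migration is degenerate), and sub-stoichiometric acid chloride limits the diester.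

**Step 13**
Reactants: 22 (3S,4S)-4-hydroxyhexa-1,5-dien-3-yl prop-2-enoate
Product: 24 tert-butyl (2E)-3-[(2S,3S)-3-hydroxy-6-oxo-3,6-dihydro-2H-pyran-2-yl]prop-2-enoate, via vinyl lactone 23 (not isolated)
Conditions: second-generation Hoveyda–Grubbs catalyst (H2IMes)Cl2Ru=CH(C6H4-2-OiPr) (5 mol %), CH2Cl2 (0.01 M), 40 °C; then tert-butyl acrylate (8 equiv), further 5 mol % catalyst, 40 °C
Reagents that add atoms: tert-butyl acrylate, C=CC(=O)OC(C)(C)C
Why: Ring-closing metathesis starts at the vinyl group beside the free hydroxyl and closes onto the acrylate to give the six-membered unsaturated lactone (5,6-cis fixed by the threo diol), after which cross-metathesis of the remaining vinyl group gives the (E)-enoate while the conjugated ring alkene stays inert.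

**Step 14**
Reactants: 24 tert-butyl (2E)-3-[(2S,3S)-3-hydroxy-6-oxo-3,6-dihydro-2H-pyran-2-yl]prop-2-enoate; 17 (2E,4E,6R,11S)-11-[(tert-butyldimethylsilyl)oxy]-4,6-dimethyldodeca-2,4-dienoic acid
Product: 25 (2S,3S)-2-[(1E)-3-tert-butoxy-3-oxoprop-1-en-1-yl]-6-oxo-3,6-dihydro-2H-pyran-3-yl (2E,4E,6R,11S)-11-[(tert-butyldimethylsilyl)oxy]-4,6-dimethyldodeca-2,4-dienoate
Conditions: DCC (1.3 equiv), DMAP (10 mol %), CH2Cl2, 0 °C to rt
Reagents that add atoms: none
Why: Steglich esterification acylates the secondary allylic alcohol with retention at C5 under nearly neutral conditions, with only catalytic DMAP to limit base-induced elimination to the 2-pyranone.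

**Step 15**
Reactants: 25 (the protected ester from step 14)
Product: 26 (2E)-3-[(2S,3S)-3-{[(2E,4E,6R,11S)-11-hydroxy-4,6-dimethyldodeca-2,4-dienoyl]oxy}-6-oxo-3,6-dihydro-2H-pyran-2-yl]prop-2-enoic acid (CNP0107712.2)
Conditions: CF3CO2H/CH2Cl2/H2O (10:10:1), 0 °C to rt; MeOH co-evaporation; reverse-phase chromatography
Reagents that add atoms: none
Why: Acidolysis cleaves the tert-butyl ester by alkyl–oxygen fission and the silyl ether by protodesilylation in one operation, while the lactone, the dienoate ester and all four stereocentres are stable to aqueous CF3CO2H.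

**Compound list**
1 | (R)-β-citronellene, (3R)-3,7-dimethylocta-1,6-diene | C=C[C@H](C)CCC=C(C)C | starting material
2 | (4R)-4-methylhex-5-enal | C=C[C@H](C)CCC=O | intermediate
3 | (4R)-4-methylhex-5-en-1-ol | C=C[C@H](C)CCCO | intermediate
4 | (3R)-6-bromo-3-methylhex-1-ene | C=C[C@H](C)CCCBr | intermediate
5 | (S)-propylene oxide, (2S)-2-methyloxirane | C[C@H]1CO1 | starting material
6 | [(4R)-4-methylhex-5-en-1-yl]magnesium bromide | C=C[C@H](C)CCC[Mg]Br | intermediate
7 | (2S,7R)-7-methylnon-8-en-2-ol | C=C[C@H](C)CCCC[C@H](C)O | intermediate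
8 | tert-butyldimethyl{[(2S,7R)-7-methylnon-8-en-2-yl]oxy}silane | C=C[C@H](C)CCCC[C@H](C)O[Si](C)(C)C(C)(C)C | intermediate
9 | 3-{(2R,7S)-7-[(tert-butyldimethylsilyl)oxy]octan-2-yl}-1,2,4-trioxolane (secondary ozonide, both ring epimers) | C1OC(OO1)[C@H](C)CCCC[C@H](C)O[Si](C)(C)C(C)(C)C | intermediate
10 | (2R,7S)-7-[(tert-butyldimethylsilyl)oxy]-2-methyloctanal | O=C[C@H](C)CCCC[C@H](C)O[Si](C)(C)C(C)(C)C | intermediate
11 | (4R,9S)-9-[(tert-butyldimethylsilyl)oxy]-2,4-dimethyldec-1-en-3-ol (both C3 epimers) | C=C(C)C(O)[C@H](C)CCCC[C@H](C)O[Si](C)(C)C(C)(C)C | intermediate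
12 | 1-ethoxyethenyl ether of 11 (mixed ketene acetal), tert-butyl{[(2S,7R)-8-(1-ethoxyethenyloxy)-7,9-dimethyldec-9-en-2-yl]oxy}dimethylsilane | C=C(OCC)OC(C(C)=C)[C@H](C)CCCC[C@H](C)O[Si](C)(C)C(C)(C)C | intermediate
13 | ethyl (4E,6R,11S)-11-[(tert-butyldimethylsilyl)oxy]-4,6-dimethyldodec-4-enoate | CCOC(=O)CC/C(C)=C/[C@H](C)CCCC[C@H](C)O[Si](C)(C)C(C)(C)C | intermediate
14 | ethyl (4E,6R,11S)-11-[(tert-butyldimethylsilyl)oxy]-4,6-dimethyl-2-(phenylselanyl)dodec-4-enoate (both C2 epimers) | CCOC(=O)C([Se]c1ccccc1)C/C(C)=C/[C@H](C)CCCC[C@H](C)O[Si](C)(C)C(C)(C)C | intermediate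
15 | ethyl (4E,6R,11S)-2-(benzeneseleninyl)-11-[(tert-butyldimethylsilyl)oxy]-4,6-dimethyldodec-4-enoate | CCOC(=O)C([Se](=O)c1ccccc1)C/C(C)=C/[C@H](C)CCCC[C@H](C)O[Si](C)(C)C(C)(C)C | intermediate
16 | ethyl (2E,4E,6R,11S)-11-[(tert-butyldimethylsilyl)oxy]-4,6-dimethyldodeca-2,4-dienoate | CCOC(=O)/C=C/C(C)=C/[C@H](C)CCCC[C@H](C)O[Si](C)(C)C(C)(C)C | intermediate
17 | (2E,4E,6R,11S)-11-[(tert-butyldimethylsilyl)oxy]-4,6-dimethyldodeca-2,4-dienoic acid | OC(=O)/C=C/C(C)=C/[C@H](C)CCCC[C@H](C)O[Si](C)(C)C(C)(C)C | intermediate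
18 | dimethyl (4R,5R)-2,2-dimethyl-1,3-dioxolane-4,5-dicarboxylate (dimethyl 2,3-O-isopropylidene-L-tartrate) | COC(=O)[C@@H]1OC(C)(C)O[C@H]1C(=O)OC | starting material
19 | (4R,5R)-2,2-dimethyl-1,3-dioxolane-4,5-dicarbaldehyde | O=C[C@@H]1OC(C)(C)O[C@H]1C=O | intermediate
20 | (4S,5S)-2,2-dimethyl-4,5-divinyl-1,3-dioxolane | C=C[C@@H]1OC(C)(C)O[C@H]1C=C | intermediate
21 | (3S,4S)-hexa-1,5-diene-3,4-diol | C=C[C@H](O)[C@@H](O)C=C | intermediate
22 | (3S,4S)-4-hydroxyhexa-1,5-dien-3-yl prop-2-enoate | C=C[C@H](OC(=O)C=C)[C@@H](O)C=C | intermediate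
23 | (5S,6S)-6-ethenyl-5-hydroxy-5,6-dihydro-2H-pyran-2-one | C=C[C@@H]1OC(=O)C=C[C@@H]1O | intermediate
24 | tert-butyl (2E)-3-[(2S,3S)-3-hydroxy-6-oxo-3,6-dihydro-2H-pyran-2-yl]prop-2-enoate | CC(C)(C)OC(=O)/C=C/[C@@H]1OC(=O)C=C[C@@H]1O | intermediate
25 | (2S,3S)-2-[(1E)-3-tert-butoxy-3-oxoprop-1-en-1-yl]-6-oxo-3,6-dihydro-2H-pyran-3-yl (2E,4E,6R,11S)-11-[(tert-butyldimethylsilyl)oxy]-4,6-dimethyldodeca-2,4-dienoate | CC(C)(C)OC(=O)/C=C/[C@@H]1OC(=O)C=C[C@@H]1OC(=O)/C=C/C(C)=C/[C@H](C)CCCC[C@H](C)O[Si](C)(C)C(C)(C)C | intermediate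
26 | (2E)-3-[(2S,3S)-3-{[(2E,4E,6R,11S)-11-hydroxy-4,6-dimethyldodeca-2,4-dienoyl]oxy}-6-oxo-3,6-dihydro-2H-pyran-2-yl]prop-2-enoic acid | OC(=O)/C=C/[C@@H]1OC(=O)C=C[C@@H]1OC(=O)/C=C/C(C)=C/[C@H](C)CCCC[C@H](C)O | target

**Totals**
Total step count: 15. Longest linear sequence: 11 steps (steps 1–9, 14, 15; 1 → 26). The core branch 18 → 24 is 4 steps.

**Three steps most likely to fail**

Step 13 (one-pot ring closure and cross-metathesis). The risks are competing butenolide formation and a sluggish cross-metathesis on the hydroxy-lactone. The fallback sets out from 23 and comes back at 25, leaving out 24. The metathesis is stopped after ring closure and the vinyl lactone 23 is isolated. It is esterified with acid 17 (DCC, catalytic DMAP) to give the vinyl lactone dienoate F1. The cross-metathesis of F1 with tert-butyl acrylate is then run as the last carbon–carbon bond formation with the same ruthenium catalyst; the hindered, conjugated dienoate alkenes of F1 should not take part.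

Step 14 (esterification of 24). Once acylated, the C5 acyloxy group sits next to a vinylogously acidic C6–H, so elimination to a 2-pyranone can compete, and the dienoic acid may acylate slowly. The fallback makes the ester bond before the lactone exists; it sets out from 21 (with 17) and comes back at 25. Diol 21, used in excess, is mono-acylated with 17 (DCC, DMAP) to give the hydroxy dienoate F2. The remaining hydroxyl is acylated with acryloyl chloride to give the mixed acrylate dienoate diester F3. Ring-closing metathesis of F3 gives the vinyl lactone dienoate F1 already described, and cross-metathesis with tert-butyl acrylate returns to 25.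

Step 10 (one-pot partial reduction and methylenation). The risks are over-reduction, an unstable dialdehyde and a volatile product. The fallback avoids any aldehyde; it sets out from 18 and comes back at 20. Ester 18 is reduced with LiAlH4 to 2,3-O-isopropylidene-L-threitol F4. F4 is converted with TsCl/pyridine into its ditosylate F5. Excess dimethylsulfonium methylide (trimethylsulfonium iodide, n-BuLi, THF, −10 °C to rt) then turns each CH2OTs group into a vinyl group by alkylation and ylide-mediated elimination.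

**Further compounds**
F1 | step 13 | (2S,3S)-2-ethenyl-6-oxo-3,6-dihydro-2H-pyran-3-yl (2E,4E,6R,11S)-11-[(tert-butyldimethylsilyl)oxy]-4,6-dimethyldodeca-2,4-dienoate | C=C[C@@H]1OC(=O)C=C[C@@H]1OC(=O)/C=C/C(C)=C/[C@H](C)CCCC[C@H](C)O[Si](C)(C)C(C)(C)C
F2 | step 14 | (3S,4S)-4-hydroxyhexa-1,5-dien-3-yl (2E,4E,6R,11S)-11-[(tert-butyldimethylsilyl)oxy]-4,6-dimethyldodeca-2,4-dienoate | C=C[C@H](OC(=O)/C=C/C(C)=C/[C@H](C)CCCC[C@H](C)O[Si](C)(C)C(C)(C)C)[C@@H](O)C=C
F3 | step 14 | (3S,4S)-4-(prop-2-enoyloxy)hexa-1,5-dien-3-yl (2E,4E,6R,11S)-11-[(tert-butyldimethylsilyl)oxy]-4,6-dimethyldodeca-2,4-dienoate | C=C[C@H](OC(=O)/C=C/C(C)=C/[C@H](C)CCCC[C@H](C)O[Si](C)(C)C(C)(C)C)[C@@H](OC(=O)C=C)C=C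
F4 | step 10 | [(4S,5S)-2,2-dimethyl-1,3-dioxolane-4,5-diyl]dimethanol (2,3-O-isopropylidene-L-threitol) | OC[C@@H]1OC(C)(C)O[C@H]1CO
F5 | step 10 | [(4S,5S)-2,2-dimethyl-1,3-dioxolane-4,5-diyl]bis(methylene) bis(4-methylbenzenesulfonate) | Cc1ccc(cc1)S(=O)(=O)OC[C@@H]1OC(C)(C)O[C@H]1COS(=O)(=O)c1ccc(C)cc1
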